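**Retrosynthetic overview**

- Feature: ring A is a 1,4-disubstituted benzene, with C1' carrying the CH2CH2O-acyl arm and C4' the hydroxyl. It is one H2 short of a 4-substituted cyclohex-2-enone with the ketone at C4', so the arene is built as a carbocycle and aromatised last.
- Last disconnection: bongardol ⇒ racemic 2-(4-oxocyclohex-2-en-1-yl)ethyl octacosanoate, by dehydrogenation across C2'–C3'.
- Key disconnection: that enone ⇒ 4-oxobutyl octacosanoate + methyl vinyl ketone. The Michael addition forms C1'–C2' (aldehyde α-carbon to enone CH2 terminus) and the aldol condensation forms C5'–C6' (ketone methyl carbon to aldehyde carbon).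
- Aldehyde ⇒ octacosanoic acid + butane-1,4-diol, by mono-esterification and oxidation of the free hydroxyl.
- Ring order: ring A is the only ring. It is closed as a cyclohexenone in step 3 and becomes aromatic in step 4.

Key step: step 3

Remark: the target has no stereocentre; the one centre created in step 3 (C1') is racemic and is removed in step 4.
Remark: every intermediate carries a C28 chain and is a wax, so solvents and temperatures are chosen to keep the material dissolved.

**Route**

Step 1
Reactants: 1 octacosanoic acid; 2 butane-1,4-diol
Product: 3 4-hydroxybutyl octacosanoate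
Conditions: 2 (6 equiv), p-toluenesulfonic acid monohydrate (TsOH·H2O, 5 mol%), toluene, reflux, Dean–Stark trap
Reagents that add atoms: none
Why: Fischer esterification driven by azeotropic removal of water; with a large excess of the symmetrical diol the monoester should predominate, and the water-soluble diol and the non-polar diester are easily separated from it.

Step 2
Reactants: 3 4-hydroxybutyl octacosanoate
Product: 4 4-oxobutyl octacosanoate
Conditions: TEMPO ((2,2,6,6-tetramethylpiperidin-1-yl)oxyl, 10 mol%), PhI(OAc)2 (1.1 equiv), CH2Cl2, 25 °C
Reagents that add atoms: none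
Why: Oxoammonium-mediated oxidation of a primary alcohol (nitroxyl catalyst with PhI(OAc)2 as terminal oxidant) should stop at the aldehyde in a water-free medium, leave the ester untouched, and run at a temperature where the waxy substrate stays in solution.

Step 3
Reactants: 4 4-oxobutyl octacosanoate; 5 methyl vinyl ketone
Product: 8 rac-2-(4-oxocyclohex-2-en-1-yl)ethyl octacosanoate, via 3-formyl-6-oxoheptyl octacosanoate 6 (not isolated), via 2-(2-hydroxy-4-oxocyclohexyl)ethyl octacosanoate 7 (not isolated)
Conditions: 5 (2 equiv), pyrrolidine (20 mol%), PhCO2H (20 mol%), toluene, 35 °C, slow addition of 4; then excess 5 stripped, AcOH (1 equiv), 70 °C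
Reagents that add atoms: none
Why: Pyrrolidine condenses with aldehyde 4 to an enamine whose nucleophilic carbon (the aldehyde α-carbon, future C1') adds to the terminal CH2 of 5 (future C2'), and hydrolysis of the resulting iminium returns the catalyst and gives keto aldehyde 6 (Michael addition by enamine catalysis). On warming with pyrrolidinium acetate the methyl ketone of 6 is enolised through its enamine and its methyl carbon (future C5') attacks the aldehyde carbon (future C6') to give ketol 7, which loses water to the conjugated enone 8; the closest known reaction type is the amine-mediated Robinson-type annulation of α-monosubstituted aldehydes with methyl vinyl ketone to 4-substituted cyclohex-2-enones. Ring A is closed as a carbocycle by a 6-(enolendo)-exo-trig aldol, the only closure open to 6 because every other enol/carbonyl pairing would give a four-membered ring. The one new stereocentre, C1', forms under an achiral catalyst without control, so 6, 7 and 8 are racemic (7 also as a diastereomer mixture), which does not matter because C1' becomes sp2 in step 4. The step needs cross-selectivity (Michael addition to 5 ahead of self-aldol of 4) and a fixed 1,4-relation of side chain and oxygen: the first is secured by adding 4 slowly into an excess of 5 so that free aldehyde stays dilute, the second by connectivity, since the aldehyde α-carbon and the ketone carbon must end up para. The ester should be spared because the medium is a buffered amine salt and because the acyloxy group sits γ to the aldehyde, where no β-elimination from the enamine is possible.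

Step 4
Reactants: 8 rac-2-(4-oxocyclohex-2-en-1-yl)ethyl octacosanoate
Product: 10 bongardol (2-(4-hydroxyphenyl)ethyl octacosanoate), via 2-(4-oxocyclohexa-2,5-dien-1-yl)ethyl octacosanoate 9 (not isolated)
Conditions: Pd(O2CCF3)2 (5 mol%), 2-(dimethylamino)pyridine (10 mol%), TsOH·H2O (20 mol%), O2 (1 atm), DMSO/PhCl, 80 °C
Reagents that add atoms: none
Why: Aerobic palladium-catalysed dehydrogenation of a cyclohexenone to a phenol: a divalent palladium enolate forms at C3', β-hydride elimination from C2' gives dienone 9, which tautomerises to the phenol, while O2 returns zerovalent palladium to divalent palladium; the remote ester is inert, and any double-bond isomer of 8 formed in step 3 should converge on the same phenol.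

**Compound list**

1 | octacosanoic acid | CCCCCCCCCCCCCCCCCCCCCCCCCCCC(=O)O | starting material
2 | butane-1,4-diol | OCCCCO | starting material
3 | 4-hydroxybutyl octacosanoate | CCCCCCCCCCCCCCCCCCCCCCCCCCCC(=O)OCCCCO | intermediate
4 | 4-oxobutyl octacosanoate | CCCCCCCCCCCCCCCCCCCCCCCCCCCC(=O)OCCCC=O | intermediate
5 | methyl vinyl ketone (but-3-en-2-one) | CC(=O)C=C | starting material
6 | 3-formyl-6-oxoheptyl octacosanoate (racemic) | CCCCCCCCCCCCCCCCCCCCCCCCCCCC(=O)OCCC(C=O)CCC(C)=O | intermediate
7 | 2-(2-hydroxy-4-oxocyclohexyl)ethyl octacosanoate (racemic, mixture of diastereomers) | CCCCCCCCCCCCCCCCCCCCCCCCCCCC(=O)OCCC1CCC(=O)CC1O | intermediate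
8 | rac-2-(4-oxocyclohex-2-en-1-yl)ethyl octacosanoate | CCCCCCCCCCCCCCCCCCCCCCCCCCCC(=O)OCCC1C=CC(=O)CC1 | intermediate
9 | 2-(4-oxocyclohexa-2,5-dien-1-yl)ethyl octacosanoate | CCCCCCCCCCCCCCCCCCCCCCCCCCCC(=O)OCCC1C=CC(=O)C=C1 | intermediate
10 | bongardol, 2-(4-hydroxyphenyl)ethyl octacosanoate | CCCCCCCCCCCCCCCCCCCCCCCCCCCC(=O)OCCc1ccc(O)cc1 | target

**Step count**

Total steps: 4. Longest linear sequence: 4 steps (from octacosanoic acid 1).

**Steps most likely to fail**

1. Step 3. What may go wrong: self-aldol condensation of the aldehyde, amine-initiated oligomerisation of the enone, a second Michael addition, or stalling at the open-chain stage without ring closure. The fallback sets out from 4 and comes back to the route at 8. Aldehyde 4 is condensed with pyrrolidine (1.2 equiv, K2CO3, toluene, 0–25 °C) to the preformed enamine (E)-4-(pyrrolidin-1-yl)but-3-en-1-yl octacosanoate F1, so that no free aldehyde meets a base. F1 is treated with 5 (1.2 equiv, toluene, 25–60 °C) in a Stork enamine Michael addition to give the adduct enamine 6-oxo-3-(pyrrolidin-1-ylmethylidene)heptyl octacosanoate F2, which is hydrolysed in the flask with aqueous AcOH/NaOAc buffer to keto aldehyde 6, this time isolated. Compound 6 is then closed in a separate operation with catalytic TsOH·H2O in toluene under a Dean–Stark trap (acid-catalysed aldol condensation through 7) to give 8.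

2. Step 4. What may go wrong: aggregation of the palladium catalyst to inactive metal in the co-solvent needed to dissolve the waxy substrate, or incomplete turnover so that the oxidation stalls. The fallback sets out from 8 and comes back at 10. CuBr2 (2.2 equiv) in refluxing EtOAc/CHCl3 brominates the ketone α-CH2 (C3') to give 2-(5-bromo-4-oxocyclohex-2-en-1-yl)ethyl octacosanoate F3. Heating crude F3 with LiBr and Li2CO3 in DMF at 110 °C eliminates HBr to dienone 9, which tautomerises to 10.

3. Step 1. What may go wrong: over-acylation to the diester and acid-catalysed cyclodehydration of the diol, which together erode the mono-selectivity. The fallback sets out from 1 and comes back at 4, replacing steps 1 and 2. Acid 1 is esterified with pent-4-en-1-ol (C=CCCCO, 1.5 equiv; TsOH·H2O cat., toluene, Dean–Stark trap), an alcohol with a single hydroxyl, to give pent-4-en-1-yl octacosanoate F4. Lemieux–Johnson cleavage of the terminal alkene (OsO4 cat., NaIO4, 2,6-lutidine, THF/H2O, 30 °C) removes the terminal CH2 and gives aldehyde 4 directly.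

**Further compounds**

F1 | step 3 | (E)-4-(pyrrolidin-1-yl)but-3-en-1-yl octacosanoate | CCCCCCCCCCCCCCCCCCCCCCCCCCCC(=O)OCC/C=C/N1CCCC1
F2 | step 3 | 6-oxo-3-(pyrrolidin-1-ylmethylidene)heptyl octacosanoate | CCCCCCCCCCCCCCCCCCCCCCCCCCCC(=O)OCCC(=CN1CCCC1)CCC(C)=O
F3 | step 4 | 2-(5-bromo-4-oxocyclohex-2-en-1-yl)ethyl octacosanoate | CCCCCCCCCCCCCCCCCCCCCCCCCCCC(=O)OCCC1C=CC(=O)C(Br)C1
F4 | step 1 | pent-4-en-1-yl octacosanoate | CCCCCCCCCCCCCCCCCCCCCCCCCCCC(=O)OCCCC=C
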